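**Plan**
Numbering: germacrane numbering (ring C1–C10; butenolide O–C12(=O)–C11=C7–C6; C13 on C11, C14 on C10, C15 on C4).
Cuts: the ester C–O bonds at O8, O10 and O13; C10–O (hydration of a C10=C14 enone); the ring bond C1–C10; then, in one stroke, O–C6 and C7=C11 of the butenolide; last C6–C7 and C8–C9.
Feature used: in the open form C6 is a secondary carbinol next to the C7 ketone (an α-ketol flanked by the C4–C5 epoxide), so a phosphono acid can be attached to C6 through oxygen with inversion and closed onto C7=O as the five-membered lactone.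
Forward: an epoxy aldehyde (C1–C6, from geraniol) and an alkenyl Grignard (C7–C10, from prenal and 2,3-dibromopropene) are joined at C6–C7; ozonolysis frees the C7 ketone and C1 aldehyde; the butenolide is annulated; the ten-membered ring is closed last at C1–C10; hydration and acylations finish.
Stereochemistry: C4/C5 from Sharpless epoxidation; C6 from Felkin–Anh addition followed by inversion in the key step; C8 from CBS reduction; C10 from peripheral oxygen capture on the macrocycle; the Z ester from angelic acid.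

Key step: step 12

Assumption: ethyl 2-(diethoxyphosphoryl)acrylate (14) is taken as purchasable; it is otherwise one step from triethyl phosphonoacetate and paraformaldehyde.
Remark: 20 is carried as a mixture of C1 epimers, since both give the same ketone 21.

**Step 1**
Reactants: 1 geraniol
Product: 2 (2R,3R)-2,3-epoxygeraniol
Conditions: Ti(OiPr)4 (cat.), D-(−)-diethyl tartrate (cat.), t-BuOOH, 4 Å molecular sieves, CH2Cl2, −20 °C
Reagents that add atoms: tert-butyl hydroperoxide CC(C)(C)OO
Why: Sharpless asymmetric epoxidation of the allylic alcohol, in which the D-tartrate ligand directs oxygen to the alkene face that gives the (2R,3R) epoxide (C5 and C4 of the target) and the isolated trisubstituted alkene is left alone.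

**Step 2**
Reactants: 2 (2R,3R)-2,3-epoxygeraniol
Product: 3 (2S,3R)-2,3-epoxygeranial
Conditions: Dess–Martin periodinane, pyridine, CH2Cl2, 0 °C to rt
Reagents that add atoms: none
Why: Dess–Martin oxidation of the primary epoxy alcohol to the aldehyde under buffered conditions that should not epimerize the α-carbon (its descriptor changes only through priorities).

**Step 3**
Reactants: 4 3-methylbut-2-enal
Product: 5 2-iodo-3-methylbut-2-enal
Conditions: I2, pyridine, CH2Cl2, 0 °C to rt
Reagents that add atoms: iodine II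
Why: α-Iodination of an enal by the addition–iodination–elimination sequence (Baylis–Hillman-type, pyridine as nucleophilic mediator), a reaction type established for β-substituted enals and enones.

**Step 4**
Reactants: 5 2-iodo-3-methylbut-2-enal; 6 2,3-dibromoprop-1-ene
Product: 7 rac-6-bromo-3-iodo-2-methylhepta-2,6-dien-4-ol
Conditions: In powder, THF/H2O, rt
Reagents that add atoms: none
Why: Indium-mediated Barbier allylation, in which only the allylic C–Br bond of 6 is metalated and the allylindium adds 1,2 to the aldehyde, leaving both alkenyl halides in place (racemic carbinol).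

**Step 5**
Reactants: 7 rac-6-bromo-3-iodo-2-methylhepta-2,6-dien-4-ol
Product: 8 6-bromo-3-iodo-2-methylhepta-2,6-dien-4-one
Conditions: Dess–Martin periodinane, pyridine, CH2Cl2, 0 °C
Reagents that add atoms: none
Why: Dess–Martin oxidation of the allylic alcohol to the α-iodo enone under neutral conditions that should not move the β,γ-alkene into conjugation.

**Step 6**
Reactants: 8 6-bromo-3-iodo-2-methylhepta-2,6-dien-4-one
Product: 9 (4S)-6-bromo-3-iodo-2-methylhepta-2,6-dien-4-ol
Conditions: (R)-2-methyl-CBS-oxazaborolidine (cat.), BH3·SMe2, THF, −30 °C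
Reagents that add atoms: none
Why: Corey–Bakshi–Shibata reduction, in which the iodoalkenyl group acts as the large substituent so that the (R)-catalyst should deliver hydride to the face giving the (4S) carbinol, the future C8.

**Step 7**
Reactants: 9 (4S)-6-bromo-3-iodo-2-methylhepta-2,6-dien-4-ol
Product: 10 (4S)-6-bromo-3-iodo-2-methyl-4-(triethylsilyloxy)hepta-2,6-diene
Conditions: Et3SiCl, imidazole, CH2Cl2, 0 °C
Reagents that add atoms: chlorotriethylsilane CC[Si](Cl)(CC)CC
Why: Standard silylation of the secondary alcohol, giving an ether that survives the organometallic and oxidative steps and can be removed late with buffered fluoride.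

**Step 8**
Reactants: 10 (4S)-6-bromo-3-iodo-2-methyl-4-(triethylsilyloxy)hepta-2,6-diene; 3 (2S,3R)-2,3-epoxygeranial
Product: 12 (1R,3S)-5-bromo-1-[(2R,3R)-3-methyl-3-(4-methylpent-3-en-1-yl)oxiran-2-yl]-2-(propan-2-ylidene)-3-(triethylsilyloxy)hex-5-en-1-ol, via alkenylmagnesium chloride 11 (not isolated)
Conditions: i-PrMgCl·LiCl, THF, −20 °C; then 3, −78 to −20 °C
Reagents that add atoms: none
Why: Iodine–magnesium exchange is selective for the alkenyl iodide over the alkenyl bromide, and the alkenyl Grignard adds to the α,β-epoxy aldehyde in the Felkin–Anh sense (anti to the epoxide C–O bond) to give the erythro carbinol, C6 (R) at this stage.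

**Step 9**
Reactants: 12 (1R,3S)-5-bromo-1-[(2R,3R)-3-methyl-3-(4-methylpent-3-en-1-yl)oxiran-2-yl]-2-(propan-2-ylidene)-3-(triethylsilyloxy)hex-5-en-1-ol
Product: 13 (1S,3S)-5-bromo-1-hydroxy-1-[(2R,3R)-3-methyl-3-(3-oxopropyl)oxiran-2-yl]-3-(triethylsilyloxy)hex-5-en-2-one
Conditions: O3, CH2Cl2, −78 °C (Sudan Red 7B end point); then PPh3, −78 °C to rt
Reagents that add atoms: ozone O=[O+][O-]
Why: Ozonolysis with reductive work-up cleaves the two electron-rich alkenes (each loses acetone) to unveil the C7 ketone and the C1 aldehyde, while the electron-poor 2-bromoalkene reacts far more slowly and should be spared by stopping at the indicator end point.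

**Step 10**
Reactants: 14 ethyl 2-(diethoxyphosphoryl)acrylate; 15 4-methoxybenzyl alcohol
Product: 16 ethyl 2-(diethoxyphosphoryl)-3-[(4-methoxybenzyl)oxy]propanoate
Conditions: t-BuOK (cat.), THF, 0 °C
Reagents that add atoms: none
Why: Base-catalysed oxa-Michael addition of the alcohol to the doubly activated vinylphosphonate.

**Step 11**
Reactants: 16 ethyl 2-(diethoxyphosphoryl)-3-[(4-methoxybenzyl)oxy]propanoate
Product: 17 2-(diethoxyphosphoryl)-3-[(4-methoxybenzyl)oxy]propanoic acid
Conditions: Me3SnOH, ClCH2CH2Cl, 80 °C; then dilute HCl wash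
Reagents that add atoms: trimethyltin hydroxide C[Sn](C)(C)O
Why: Ester cleavage with Me3SnOH, a near-neutral hydrolysis that avoids the retro-Michael (E1cB) loss of the benzyloxy group that hydroxide could cause.

**Step 12**
Reactants: 13 (1S,3S)-5-bromo-1-hydroxy-1-[(2R,3R)-3-methyl-3-(3-oxopropyl)oxiran-2-yl]-3-(triethylsilyloxy)hex-5-en-2-one; 17 2-(diethoxyphosphoryl)-3-[(4-methoxybenzyl)oxy]propanoic acid
Product: 19 (5S)-4-[(1S)-3-bromo-1-(triethylsilyloxy)but-3-en-1-yl]-3-{[(4-methoxybenzyl)oxy]methyl}-5-[(2R,3R)-3-methyl-3-(3-oxopropyl)oxiran-2-yl]furan-2(5H)-one, via phosphonoacetate ester 18 (not isolated)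
Conditions: PPh3, DIAD, THF, 0 °C; then LiCl, i-Pr2NEt, MeCN, 0 °C to rt (same flask, ca. 5 mM)
Reagents that add atoms: none
Why: PPh3 and DIAD activate the C6 hydroxyl of 13 as an oxyphosphonium ion and the carboxylate of 17 displaces it by SN2, which forms the O–C6 bond with inversion and gives ester 18; LiCl and i-Pr2NEt then generate the lithium-chelated phosphonate carbanion at C11, which adds to the adjacent C7 ketone and collapses with loss of diethyl phosphate to the C7=C11 double bond. The closest known reactions are the Mitsunobu esterification of secondary carbinols with phosphonoacetic acids and the Masamune–Roush intramolecular Horner–Wadsworth–Emmons synthesis of butenolides from ketol phosphonoacetates. The five-membered ring closes by 5-exo-trig addition of C11 to the C7 carbonyl, and the ester tether leaves no choice of alkene geometry. The only stereocenter made is C6, fixed by stereospecific inversion of the Felkin-derived erythro carbinol to the threo arrangement of the target relative to the epoxide; C11 of 17 is racemic and becomes sp2. The step needs the ketone next to the tether to be attacked in preference to the distal C1 aldehyde, which the five-membered transition state at high dilution should secure. It also needs olefination to outrun β-elimination of the benzyloxy group and enolization at C6 and C8, for which the mild amine/LiCl conditions at 0 °C are chosen.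

**Step 13**
Reactants: 19 (5S)-4-[(1S)-3-bromo-1-(triethylsilyloxy)but-3-en-1-yl]-3-{[(4-methoxybenzyl)oxy]methyl}-5-[(2R,3R)-3-methyl-3-(3-oxopropyl)oxiran-2-yl]furan-2(5H)-one
Product: 20 (4R,5R,6S,8S)-4,5-epoxy-1-hydroxy-13-(4-methoxybenzyloxy)-8-(triethylsilyloxy)germacra-7(11),10(14)-dien-12,6-olide (C1 epimers)
Conditions: CrCl2 (excess), NiCl2 (cat.), DMSO/THF, rt, slow addition of 19 (final ca. 2 mM)
Reagents that add atoms: none
Why: Intramolecular Nozaki–Hiyama–Kishi coupling, in which nickel inserts into the alkenyl bromide, the alkenylchromium species adds chemoselectively to the aldehyde (lactone, epoxide and ethers are tolerated) and high dilution favours the ten-membered ring; the C1 carbinol configuration is irrelevant because it is oxidized next.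

**Step 14**
Reactants: 20 (4R,5R,6S,8S)-4,5-epoxy-1-hydroxy-13-(4-methoxybenzyloxy)-8-(triethylsilyloxy)germacra-7(11),10(14)-dien-12,6-olide
Product: 21 (4R,5R,6S,8S)-4,5-epoxy-13-(4-methoxybenzyloxy)-1-oxo-8-(triethylsilyloxy)germacra-7(11),10(14)-dien-12,6-olide
Conditions: Dess–Martin periodinane, pyridine, CH2Cl2, 0 °C; used at once
Reagents that add atoms: none
Why: Dess–Martin oxidation converts both C1 epimers of the allylic alcohol into the single exo-methylene ketone.

**Step 15**
Reactants: 21 (4R,5R,6S,8S)-4,5-epoxy-13-(4-methoxybenzyloxy)-1-oxo-8-(triethylsilyloxy)germacra-7(11),10(14)-dien-12,6-olide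
Product: 22 (4R,5R,6S,8S,10R)-4,5-epoxy-10-hydroxy-13-(4-methoxybenzyloxy)-1-oxo-8-(triethylsilyloxy)germacr-7(11)-en-12,6-olide
Conditions: Mn(dpm)3 (cat.; dpm = 2,2,6,6-tetramethylheptane-3,5-dionate), PhSiH3, O2 (1 atm), i-PrOH/CH2Cl2, 0 °C
Reagents that add atoms: dioxygen O=O
Why: Mukaiyama-type hydrogen-atom-transfer hydration of the α-methylene ketone (H to C14, O2 capture by the tertiary C10 radical, reduction of the peroxide by the silane), which should place the hydroxyl on the outer α face with the C14 methyl β, as in peripheral oxygenation of the 1(10) unit of germacranolides; the tetrasubstituted butenolide alkene is too hindered to accept the hydrogen atom.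

**Step 16**
Reactants: 22 (4R,5R,6S,8S,10R)-4,5-epoxy-10-hydroxy-13-(4-methoxybenzyloxy)-1-oxo-8-(triethylsilyloxy)germacr-7(11)-en-12,6-olide
Product: 23 (4R,5R,6S,8S,10R)-4,5-epoxy-8,10-dihydroxy-13-(4-methoxybenzyloxy)-1-oxogermacr-7(11)-en-12,6-olide
Conditions: HF·pyridine, pyridine, THF, 0 °C
Reagents that add atoms: none
Why: Fluoride-mediated desilylation buffered with pyridine, mild enough for the epoxide, the butenolide and the tertiary ketol; the free C8 carbinol is acylated at once so that the lactone cannot migrate to O8.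

**Step 17**
Reactants: 23 (4R,5R,6S,8S,10R)-4,5-epoxy-8,10-dihydroxy-13-(4-methoxybenzyloxy)-1-oxogermacr-7(11)-en-12,6-olide; 24 angelic acid
Product: 26 (4R,5R,6S,8S,10R)-8-angeloyloxy-4,5-epoxy-10-hydroxy-13-(4-methoxybenzyloxy)-1-oxogermacr-7(11)-en-12,6-olide, via mixed anhydride 25 (not isolated)
Conditions: 24, 2,4,6-trichlorobenzoyl chloride, Et3N, toluene, rt; then 23, 75 °C
Reagents that add atoms: none
Why: Yamaguchi-type esterification through the mixed anhydride without added DMAP, conditions under which the angeloyl group should transfer without isomerization to the tiglate; the secondary C8 hydroxyl reacts and the tertiary C10 hydroxyl does not.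

**Step 18**
Reactants: 26 (4R,5R,6S,8S,10R)-8-angeloyloxy-4,5-epoxy-10-hydroxy-13-(4-methoxybenzyloxy)-1-oxogermacr-7(11)-en-12,6-olide
Product: 27 (4R,5R,6S,8S,10R)-8-angeloyloxy-4,5-epoxy-10,13-dihydroxy-1-oxogermacr-7(11)-en-12,6-olide
Conditions: DDQ, CH2Cl2/pH 7 phosphate buffer, 0 °C
Reagents that add atoms: none
Why: Oxidative cleavage of the 4-methoxybenzyl ether with DDQ, which leaves the electron-poor alkenes, the epoxide and the esters untouched.

**Step 19**
Reactants: 27 (4R,5R,6S,8S,10R)-8-angeloyloxy-4,5-epoxy-10,13-dihydroxy-1-oxogermacr-7(11)-en-12,6-olide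
Product: 28 (4R,5R,6S,8S,10R)-10,13-diacetoxy-8-angeloyloxy-4,5-epoxy-1-oxogermacr-7(11)-en-12,6-olide (target)
Conditions: Ac2O, DMAP, Et3N, CH2Cl2, rt
Reagents that add atoms: acetic anhydride CC(=O)OC(C)=O
Why: DMAP-catalysed acyl transfer (Steglich-type acetylation) to the primary C13 hydroxyl and, more slowly, to the tertiary C10 hydroxyl, with no change at any stereocenter.

**Compound list**
1 | geraniol | CC(C)=CCC/C(C)=C/CO | starting material
2 | (2R,3R)-2,3-epoxygeraniol | CC(C)=CCC[C@@]1(C)O[C@@H]1CO | intermediate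
3 | (2S,3R)-2,3-epoxygeranial | CC(C)=CCC[C@@]1(C)O[C@@H]1C=O | intermediate
4 | 3-methylbut-2-enal | CC(C)=CC=O | starting material
5 | 2-iodo-3-methylbut-2-enal | CC(C)=C(I)C=O | intermediate
6 | 2,3-dibromoprop-1-ene | C=C(Br)CBr | starting material
7 | rac-6-bromo-3-iodo-2-methylhepta-2,6-dien-4-ol | CC(C)=C(I)C(O)CC(Br)=C | intermediate
8 | 6-bromo-3-iodo-2-methylhepta-2,6-dien-4-one | CC(C)=C(I)C(=O)CC(Br)=C | intermediate
9 | (4S)-6-bromo-3-iodo-2-methylhepta-2,6-dien-4-ol | CC(C)=C(I)[C@@H](O)CC(Br)=C | intermediate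
10 | (4S)-6-bromo-3-iodo-2-methyl-4-(triethylsilyloxy)hepta-2,6-diene | CC(C)=C(I)[C@@H](O[Si](CC)(CC)CC)CC(Br)=C | intermediate
11 | alkenylmagnesium chloride from 10 (MgCl in place of I) | CC(C)=C([Mg]Cl)[C@@H](O[Si](CC)(CC)CC)CC(Br)=C | intermediate
12 | (1R,3S)-5-bromo-1-[(2R,3R)-3-methyl-3-(4-methylpent-3-en-1-yl)oxiran-2-yl]-2-(propan-2-ylidene)-3-(triethylsilyloxy)hex-5-en-1-ol | CC(C)=CCC[C@@]1(C)O[C@@H]1[C@H](O)C(=C(C)C)[C@@H](O[Si](CC)(CC)CC)CC(Br)=C | intermediate
13 | (1S,3S)-5-bromo-1-hydroxy-1-[(2R,3R)-3-methyl-3-(3-oxopropyl)oxiran-2-yl]-3-(triethylsilyloxy)hex-5-en-2-one | O=CCC[C@@]1(C)O[C@@H]1[C@H](O)C(=O)[C@@H](O[Si](CC)(CC)CC)CC(Br)=C | intermediate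
14 | ethyl 2-(diethoxyphosphoryl)acrylate | C=C(C(=O)OCC)P(=O)(OCC)OCC | starting material
15 | 4-methoxybenzyl alcohol | COc1ccc(CO)cc1 | starting material
16 | ethyl 2-(diethoxyphosphoryl)-3-[(4-methoxybenzyl)oxy]propanoate (racemic) | CCOC(=O)C(COCc1ccc(OC)cc1)P(=O)(OCC)OCC | intermediate
17 | 2-(diethoxyphosphoryl)-3-[(4-methoxybenzyl)oxy]propanoic acid (racemic) | OC(=O)C(COCc1ccc(OC)cc1)P(=O)(OCC)OCC | intermediate
18 | (1R,3S)-5-bromo-1-[(2R,3R)-3-methyl-3-(3-oxopropyl)oxiran-2-yl]-2-oxo-3-(triethylsilyloxy)hex-5-en-1-yl 2-(diethoxyphosphoryl)-3-[(4-methoxybenzyl)oxy]propanoate (C6 inverted; epimers at the phosphonate carbon) | O=CCC[C@@]1(C)O[C@@H]1[C@@H](OC(=O)C(COCc2ccc(OC)cc2)P(=O)(OCC)OCC)C(=O)[C@@H](O[Si](CC)(CC)CC)CC(Br)=C | intermediate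
19 | (5S)-4-[(1S)-3-bromo-1-(triethylsilyloxy)but-3-en-1-yl]-3-{[(4-methoxybenzyl)oxy]methyl}-5-[(2R,3R)-3-methyl-3-(3-oxopropyl)oxiran-2-yl]furan-2(5H)-one | O=CCC[C@@]1(C)O[C@@H]1[C@H]1OC(=O)C(COCc2ccc(OC)cc2)=C1[C@@H](O[Si](CC)(CC)CC)CC(Br)=C | intermediate
20 | (4R,5R,6S,8S)-4,5-epoxy-1-hydroxy-13-(4-methoxybenzyloxy)-8-(triethylsilyloxy)germacra-7(11),10(14)-dien-12,6-olide (C1 epimers) | CC[Si](CC)(CC)O[C@H]1CC(=C)C(O)CC[C@@]2(C)O[C@@H]2[C@H]2OC(=O)C(COCc3ccc(OC)cc3)=C12 | intermediate
21 | (4R,5R,6S,8S)-4,5-epoxy-13-(4-methoxybenzyloxy)-1-oxo-8-(triethylsilyloxy)germacra-7(11),10(14)-dien-12,6-olide | CC[Si](CC)(CC)O[C@H]1CC(=C)C(=O)CC[C@@]2(C)O[C@@H]2[C@H]2OC(=O)C(COCc3ccc(OC)cc3)=C12 | intermediate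
22 | (4R,5R,6S,8S,10R)-4,5-epoxy-10-hydroxy-13-(4-methoxybenzyloxy)-1-oxo-8-(triethylsilyloxy)germacr-7(11)-en-12,6-olide | CC[Si](CC)(CC)O[C@H]1C[C@@](C)(O)C(=O)CC[C@@]2(C)O[C@@H]2[C@H]2OC(=O)C(COCc3ccc(OC)cc3)=C12 | intermediate
23 | (4R,5R,6S,8S,10R)-4,5-epoxy-8,10-dihydroxy-13-(4-methoxybenzyloxy)-1-oxogermacr-7(11)-en-12,6-olide | O[C@H]1C[C@@](C)(O)C(=O)CC[C@@]2(C)O[C@@H]2[C@H]2OC(=O)C(COCc3ccc(OC)cc3)=C12 | intermediate
24 | angelic acid, (Z)-2-methylbut-2-enoic acid | C/C=C(/C)C(=O)O | starting material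
25 | angelic 2,4,6-trichlorobenzoic anhydride | C/C=C(/C)C(=O)OC(=O)c1c(Cl)cc(Cl)cc1Cl | intermediate
26 | (4R,5R,6S,8S,10R)-8-angeloyloxy-4,5-epoxy-10-hydroxy-13-(4-methoxybenzyloxy)-1-oxogermacr-7(11)-en-12,6-olide | C/C=C(/C)C(=O)O[C@H]1C[C@@](C)(O)C(=O)CC[C@@]2(C)O[C@@H]2[C@H]2OC(=O)C(COCc3ccc(OC)cc3)=C12 | intermediate
27 | (4R,5R,6S,8S,10R)-8-angeloyloxy-4,5-epoxy-10,13-dihydroxy-1-oxogermacr-7(11)-en-12,6-olide | C/C=C(/C)C(=O)O[C@H]1C[C@@](C)(O)C(=O)CC[C@@]2(C)O[C@@H]2[C@H]2OC(=O)C(CO)=C12 | intermediate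
28 | (4R,5R,6S,8S,10R)-10,13-diacetoxy-8-angeloyloxy-4,5-epoxy-1-oxogermacr-7(11)-en-12,6-olide | C/C=C(/C)C(=O)O[C@H]1C[C@@](C)(OC(C)=O)C(=O)CC[C@@]2(C)O[C@@H]2[C@H]2OC(=O)C(COC(C)=O)=C12 | target

**Step count**
Total: 19 steps. Longest linear sequence: 15 steps (steps 3–9 and 12–19); steps 1–2 and 10–11 are side branches.

**Steps most likely to fail**

1. Step 13 (ring closure). Transannular strain and the rigid butenolide may slow the closure so that oligomerization or reduction of the alkenyl bromide takes over. Fallback, from 13 back to 22: the ring is closed before the butenolide is in place. Keto aldehyde 13 is submitted to the same CrCl2/NiCl2 coupling (the aldehyde reacts, the ketone does not) to give macrocyclic ketol diol F1. MnO2 oxidizes only the allylic C1 carbinol to the exo-methylene dione F2. Hydration with Mn(dpm)3, PhSiH3 and O2 gives the tertiary alcohol F3. Mitsunobu coupling of F3 with 17 gives the C6-inverted phosphonoacetate F4 (not isolated), and LiCl/i-Pr2NEt olefination closes the butenolide to 22, where the route continues.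

2. Step 12 (invertive annulation). Activation of the ketol may lead to elimination or to esterification with retention through an acyloxyphosphonium path, the free aldehyde may interfere, and the phosphonate carbanion may lose the benzyloxy group. Fallback, from 12 back to 19: C6 is inverted before the ester is made. Alcohol 12 is oxidized (Dess–Martin periodinane) to the enone F5, which is reduced under reagent control ((S)-2-methyl-CBS-oxazaborolidine, catecholborane, the alkenyl group acting as the large substituent) to the threo carbinol F6. Ozonolysis as in step 9 gives the epimeric ketol F7. Esterification with 17 with retention (EDC, DMAP) gives 18, and LiCl/i-Pr2NEt olefination gives 19.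

3. Step 15 (C10 carbinol). Oxygen capture by the planar C10 radical may occur with poor or wrong facial selectivity. Fallback, from 20 back to 22: hydration is moved to the alcohol oxidation level, where the adjacent C1 carbinol and not the enone conformation steers the face. The C1 epimers of 20 are separated and each is hydrated (Co(acac)2, PhSiH3, O2) to the 1,10-diol F8. The epimer of F8 that carries the (10R) carbinol is oxidized at C1 (SO3·pyridine, DMSO, i-Pr2NEt) to 22.

**Further compounds**
F1 | step 13 | (4R,5R,6S,8S)-4,5-epoxy-1,6-dihydroxy-8-(triethylsilyloxy)-11,12,13-trinorgermacr-10(14)-en-7-one (C1 epimers) | CC[Si](CC)(CC)O[C@H]1CC(=C)C(O)CC[C@@]2(C)O[C@@H]2[C@H](O)C1=O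
F2 | step 13 | (4R,5R,6S,8S)-4,5-epoxy-6-hydroxy-8-(triethylsilyloxy)-11,12,13-trinorgermacr-10(14)-ene-1,7-dione | CC[Si](CC)(CC)O[C@H]1CC(=C)C(=O)CC[C@@]2(C)O[C@@H]2[C@H](O)C1=O
F3 | step 13 | (4R,5R,6S,8S,10R)-4,5-epoxy-6,10-dihydroxy-8-(triethylsilyloxy)-11,12,13-trinorgermacrane-1,7-dione | CC[Si](CC)(CC)O[C@H]1C[C@@](C)(O)C(=O)CC[C@@]2(C)O[C@@H]2[C@H](O)C1=O
F4 | step 13 | (6R)-6-O-{2-(diethoxyphosphoryl)-3-[(4-methoxybenzyl)oxy]propanoyl} ester of F3 with C6 inverted | CC[Si](CC)(CC)O[C@H]1C[C@@](C)(O)C(=O)CC[C@@]2(C)O[C@@H]2[C@@H](OC(=O)C(COCc3ccc(OC)cc3)P(=O)(OCC)OCC)C1=O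
F5 | step 12 | (3S)-5-bromo-1-[(2S,3R)-3-methyl-3-(4-methylpent-3-en-1-yl)oxiran-2-yl]-2-(propan-2-ylidene)-3-(triethylsilyloxy)hex-5-en-1-one | CC(C)=CCC[C@@]1(C)O[C@@H]1C(=O)C(=C(C)C)[C@@H](O[Si](CC)(CC)CC)CC(Br)=C
F6 | step 12 | (1S,3S)-5-bromo-1-[(2R,3R)-3-methyl-3-(4-methylpent-3-en-1-yl)oxiran-2-yl]-2-(propan-2-ylidene)-3-(triethylsilyloxy)hex-5-en-1-ol | CC(C)=CCC[C@@]1(C)O[C@@H]1[C@@H](O)C(=C(C)C)[C@@H](O[Si](CC)(CC)CC)CC(Br)=C
F7 | step 12 | (1R,3S)-5-bromo-1-hydroxy-1-[(2R,3R)-3-methyl-3-(3-oxopropyl)oxiran-2-yl]-3-(triethylsilyloxy)hex-5-en-2-one | O=CCC[C@@]1(C)O[C@@H]1[C@@H](O)C(=O)[C@@H](O[Si](CC)(CC)CC)CC(Br)=C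
F8 | step 15 | (4R,5R,6S,8S,10R)-4,5-epoxy-1,10-dihydroxy-13-(4-methoxybenzyloxy)-8-(triethylsilyloxy)germacr-7(11)-en-12,6-olide (single C1 epimer) | CC[Si](CC)(CC)O[C@H]1C[C@@](C)(O)C(O)CC[C@@]2(C)O[C@@H]2[C@H]2OC(=O)C(COCc3ccc(OC)cc3)=C12
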